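**Plan**

- Numbering runs from C1 (alkyne CH) to C15 (ethyl CH3); the only ring is the oxocene O, C7–C13. Enabling feature: ring carbon C11 is a CH2 between the chloroalkene carbon C10 and C12, so with C12 as a ketone C11 is an enolate carbon and C10 can carry iodine beside its chlorine.
- Retrosynthetic cuts, in order: C3=C4 (Peterson enyne olefination), C5–C6 (syn-chloroallylboration of a C6 aldehyde), C12–Br (from a C12 ketone), ring bond C10–C11 (palladium enolate alkenylation), C11–C12 (MeMgBr on a Weinreb amide), C7–C8 (glycolate alkylation), O–C7 (etherification).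
- Forward: a C8–C10 (Z)-chloro-iodo-allyl iodide and the C12–C15 hydroxy amide are joined through a glycolate unit (C6–C7). The single ring then closes at C10–C11, followed by the C12 bromide and the C1–C5 side chain.
- Stereochemistry: C13 from (R)-2-hydroxybutanoic acid; C7 from the (S)-4-benzyl-oxazolidinone auxiliary; C9=C10 from trans-hydroalumination/iodination; C12 from cis-selective hydride reduction then SN2 inversion; C5/C6 from a reagent-controlled (Z)-γ-chloroallylborane; C3=C4 (Z) from the Peterson step.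

Key step: step 11

Remark: the (Z)-γ-chloroallylborane is assumed to show the same aldehyde-face preference as the parent allyl-diisopinocampheylborane of the same pinene series.

**Route**

Step 1
Reactants: 1 propargyl alcohol
Product: 2 3-chloroprop-2-yn-1-ol
Conditions: aq NaOCl, 0 °C → rt
Reagents that add atoms: sodium hypochlorite, [Na+].[O-]Cl
Why: Hypohalite chlorination of a terminal alkyne, in which the acetylide formed in the alkaline medium is chlorinated at carbon while the primary alcohol is not oxidised under basic conditions.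

Step 2
Reactants: 2 3-chloroprop-2-yn-1-ol
Product: 4 (Z)-3-chloro-3-iodoprop-2-en-1-ol, via cyclic lithium alkenylalanate 3 (not isolated)
Conditions: LiAlH4, THF, −30 → 0 °C; then I2, THF, −78 °C
Reagents that add atoms: iodine, [I][I]
Why: Alkoxide-directed trans-hydroalumination of the 1-chloroalkyne puts aluminium on the chlorine-bearing carbon cis to the CH2O group, and iodinolysis of the C–Al bond with retention (hydroalumination–iodination of a propargylic alcohol) gives the Z chloro-iodo-alkene with iodine cis to the carbinol carbon.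

Step 3
Reactants: 4 (Z)-3-chloro-3-iodoprop-2-en-1-ol
Product: 5 (Z)-1-chloro-1,3-diiodoprop-1-ene (vinylic iodine cis to CH2I)
Conditions: PPh3, I2, imidazole, CH2Cl2, 0 °C, dark
Reagents that add atoms: iodine, [I][I]
Why: Appel-type iodination converts the primary allylic alcohol into the iodide by SN2 at CH2 without touching the alkene geometry.

Step 4
Reactants: 6 (R)-2-hydroxybutanoic acid
Product: 7 (R)-2-hydroxy-N-methoxy-N-methylbutanamide
Conditions: MeNHOMe·HCl, EDC·HCl, HOBt, N-methylmorpholine, CH2Cl2, 0 °C → rt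
Reagents that add atoms: N,O-dimethylhydroxylamine hydrochloride, CNOC.Cl
Why: Carbodiimide/HOBt amidation, in which the amine captures the active ester faster than the secondary hydroxyl and C13 is not epimerised.

Step 5
Reactants: 7 (R)-2-hydroxy-N-methoxy-N-methylbutanamide; 8 bromoacetic acid
Product: 9 2-{[(2R)-1-[methoxy(methyl)amino]-1-oxobutan-2-yl]oxy}acetic acid
Conditions: NaH (3 equiv), THF, 0 °C → rt; aq HCl work-up
Reagents that add atoms: none
Why: Williamson etherification, in which the sodium alkoxide of 7 displaces bromide from sodium bromoacetate at a primary carbon and forms the O–C7 bond without touching C13.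

Step 6
Reactants: 9 the glycolic acid ether; 10 (S)-4-benzyl-2-oxazolidinone
Product: 12 (4S)-4-benzyl-3-(2-{[(2R)-1-[methoxy(methyl)amino]-1-oxobutan-2-yl]oxy}acetyl)oxazolidin-2-one, via mixed pivalic anhydride 11 (not isolated)
Conditions: PivCl, Et3N, THF, −20 °C; then 10, LiCl, −20 °C → rt
Reagents that add atoms: none
Why: N-acylation of the oxazolidinone through a mixed anhydride occurs at the less hindered carbonyl of 11 under LiCl/Et3N activation and needs no strong base.

Step 7
Reactants: 12 the glycolyl imide; 5 (Z)-1-chloro-1,3-diiodoprop-1-ene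
Product: 14 (4S)-4-benzyl-3-[(2R,4Z)-5-chloro-5-iodo-2-{[(2R)-1-[methoxy(methyl)amino]-1-oxobutan-2-yl]oxy}pent-4-enoyl]oxazolidin-2-one, via sodium Z-enolate 13 (not isolated)
Conditions: NaN(SiMe3)2, THF, −78 °C; then 5, −78 → −45 °C
Reagents that add atoms: none
Why: Evans-type glycolate alkylation, in which the chelated Z sodium enolate 13 is shielded on one face by the benzyl group so that the allylic iodide (SN2 at CH2, alkene geometry untouched) enters from the other face and sets C7 as R; the imide CH2 is deprotonated in preference to the hindered C13–H next to the Weinreb amide.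

Step 8
Reactants: 14 the alkylated imide
Product: 15 (2R)-2-{[(2R,4Z)-5-chloro-1-hydroxy-5-iodopent-4-en-2-yl]oxy}-N-methoxy-N-methylbutanamide
Conditions: NaBH4, THF/H2O, 0 °C → rt
Reagents that add atoms: none
Why: Borohydride reduction of the activated N-acyl oxazolidinone releases the primary alcohol (C6) and the auxiliary, while the Weinreb amide and the vinyl halides are inert to NaBH4.

Step 9
Reactants: 15 the primary alcohol
Product: 16 (2R)-2-{[(2R,4Z)-5-chloro-5-iodo-1-(triisopropylsilyloxy)pent-4-en-2-yl]oxy}-N-methoxy-N-methylbutanamide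
Conditions: i-Pr3SiOTf, 2,6-lutidine, CH2Cl2, −78 °C
Reagents that add atoms: triisopropylsilyl triflate, CC(C)[Si](OS(=O)(=O)C(F)(F)F)(C(C)C)C(C)C
Why: Silylation of the primary alcohol with a silyl triflate at low temperature is faster than lactonisation of the alcohol onto the Weinreb amide.

Step 10
Reactants: 16 the silyl ether; 17 methylmagnesium bromide
Product: 18 (3R)-3-{[(2R,4Z)-5-chloro-5-iodo-1-(triisopropylsilyloxy)pent-4-en-2-yl]oxy}pentan-2-one
Conditions: THF, −78 → 0 °C; aq NH4Cl
Reagents that add atoms: none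
Why: Weinreb ketone synthesis, in which the N-methoxy-N-methylamide takes up one equivalent of Grignard reagent and releases the methyl ketone (C11–C12) only on work-up; the vinyl iodide does not exchange with MeMgBr at this temperature.

Step 11
Reactants: 18 the chloro-iodo-alkene methyl ketone
Product: 19 (2R,5E,8R)-5-chloro-2-ethyl-8-[(triisopropylsilyloxy)methyl]-7,8-dihydro-2H-oxocin-3(4H)-one (2,8-cis; ring carbons cis across C5=C6)
Conditions: Pd2(dba)3 (5 mol %), XPhos (12 mol %), K3PO4 (3 equiv), toluene, 70 °C, slow addition of 18 to a final 0.005 M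
Reagents that add atoms: none
Why: Proposed new method: zerovalent palladium inserts into the C10–I bond of the 1-chloro-1-iodoalkene, K3PO4 generates the palladium-bound enolate on the methyl side (C11), and C(sp2)–C(sp3) reductive elimination forms C10–C11 with retention at C10, so the iodine cis to C8 becomes C11 cis to C8 and chlorine stays on C10. The closest known reactions are palladium-catalysed intramolecular α-alkenylations of ketones with vinyl halides, which build five- to seven-membered rings, and iodine-selective couplings of 1-chloro-1-iodoalkenes; an eight-membered ring has not been closed in this way. The oxocene (O, C7–C13) closes by reductive elimination inside a nine-membered palladacycle under high dilution, helped by the ether oxygen and three sp2 ring atoms (C9, C10, C12) that lower transannular strain. No stereocentre is created; C7 and C13 are carried through and the ring alkene geometry is fixed by the substrate. The step needs insertion at C–I and not C–Cl (secured by the much weaker C–I bond), and enolisation at the unhindered methyl group and not at the tertiary α-alkoxy C13–H (secured by sterics and the mild heterogeneous base, which also guards C13 against epimerisation). The palladium enolate has no hydrogen on an adjacent sp3 carbon, so β-hydride elimination cannot intervene.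

Step 12
Reactants: 19 the oxocenone
Product: 20 (2R,3R,5E,8R)-5-chloro-2-ethyl-8-[(triisopropylsilyloxy)methyl]-3,4,7,8-tetrahydro-2H-oxocin-3-ol (hydroxyl cis to ethyl)
Conditions: LiBH(s-Bu)3, THF, −78 °C; H2O
Reagents that add atoms: none
Why: The bulky trialkylborohydride should attack the ketone from the ring face away from the adjacent C13 ethyl group and give the C12 alcohol cis to ethyl (12R), as is typical for 2-alkyl-oxocan-3-ones and their unsaturated analogues.

Step 13
Reactants: 20 the cis alcohol
Product: 21 (2R,3S,5E,8R)-3-bromo-5-chloro-2-ethyl-8-[(triisopropylsilyloxy)methyl]-3,4,7,8-tetrahydro-2H-oxocine (bromine trans to ethyl)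
Conditions: CBr4, P(n-C8H17)3, toluene, 70 °C
Reagents that add atoms: carbon tetrabromide, BrC(Br)(Br)Br
Why: Appel-type bromination of the secondary alcohol proceeds by SN2 displacement with inversion and gives the (12S) bromide trans to the ethyl group.

Step 14
Reactants: 21 the silyl-protected bromide
Product: 22 [(2R,3S,5E,8R)-3-bromo-5-chloro-2-ethyl-3,4,7,8-tetrahydro-2H-oxocin-8-yl]methanol
Conditions: Bu4NF, AcOH, THF, rt
Reagents that add atoms: none
Why: Fluoride-mediated cleavage of the primary silyl ether, with acetic acid buffering to protect the secondary bromide from elimination.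

Step 15
Reactants: 22 the primary alcohol
Product: 23 (2R,3S,5E,8R)-3-bromo-5-chloro-2-ethyl-3,4,7,8-tetrahydro-2H-oxocine-8-carbaldehyde
Conditions: Dess–Martin periodinane, CH2Cl2, 0 °C → rt
Reagents that add atoms: none
Why: Dess–Martin oxidation stops at the aldehyde under non-enolising conditions, so the α-alkoxy stereocentre C7 is preserved; the aldehyde is used at once.

Step 16
Reactants: 23 the C6 aldehyde; 24 allyl chloride
Product: 26 (1S,2S)-1-[(2R,3S,5E,8R)-3-bromo-5-chloro-2-ethyl-3,4,7,8-tetrahydro-2H-oxocin-8-yl]-2-chlorobut-3-en-1-ol, via (Z)-γ-chloroallyldiisopinocampheylborane 25 (not isolated)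
Conditions: 24, LiN(c-C6H11)2, (+)-Ipc2BOMe [from (−)-α-pinene], Et2O, −95 °C; BF3·OEt2; then 23, −95 °C; HOCH2CH2NH2 work-up
Reagents that add atoms: none
Why: Reagent-controlled allylboration through a chair Zimmerman–Traxler transition state, in which the Z geometry of 25 gives the syn chlorohydrin and the isopinocampheyl groups direct attack to the Re face of the aldehyde, setting 5S and 6S against the modest Felkin-type bias of the α-alkoxy aldehyde.

Step 17
Reactants: 26 the chlorohydrin
Product: 27 triethyl{[(1S,2S)-1-[(2R,3S,5E,8R)-3-bromo-5-chloro-2-ethyl-3,4,7,8-tetrahydro-2H-oxocin-8-yl]-2-chlorobut-3-en-1-yl]oxy}silane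
Conditions: Et3SiOTf, 2,6-lutidine, CH2Cl2, −78 °C
Reagents that add atoms: triethylsilyl triflate, CC[Si](CC)(CC)OS(=O)(=O)C(F)(F)F
Why: Silyl triflate/lutidine silylation of the secondary alcohol is fast at low temperature and not basic enough to close the chlorohydrin to an epoxide.

Step 18
Reactants: 27 the silyl-protected vinyl chlorohydrin
Product: 29 (2R,3S)-3-[(2R,3S,5E,8R)-3-bromo-5-chloro-2-ethyl-3,4,7,8-tetrahydro-2H-oxocin-8-yl]-2-chloro-3-(triethylsilyloxy)propanal, via ozonide 28 (not isolated)
Conditions: O3 (1 equiv, titrated), CH2Cl2, −78 °C; then PPh3, −78 °C → rt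
Reagents that add atoms: ozone, [O-][O+]=O
Why: Ozonolysis with reductive work-up, in which the terminal vinyl group should react with ozone much faster than the chlorine-deactivated ring alkene, so that one equivalent cleaves only the vinyl group and leaves the C4 aldehyde.

Step 19
Reactants: 29 the α-chloro aldehyde; 30 1,3-bis(triisopropylsilyl)propyne
Product: 32 triethyl{[(1S,2S,3Z)-1-[(2R,3S,5E,8R)-3-bromo-5-chloro-2-ethyl-3,4,7,8-tetrahydro-2H-oxocin-8-yl]-2-chloro-6-(triisopropylsilyl)hex-3-en-5-yn-1-yl]oxy}silane, via lithiated bis(triisopropylsilyl)propyne 31 (not isolated)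
Conditions: 30, n-BuLi, THF, −20 °C; then 29, −78 °C → rt
Reagents that add atoms: none
Why: Peterson olefination with the silyl-stabilised propargyl anion 31, whose bulky triisopropylsilyl groups are known to favour the Z enyne; the fast addition at −78 °C should leave the C5 chloride stereocentre intact.

Step 20
Reactants: 32 the doubly silylated enyne
Product: 33 (1S,2S,3Z)-1-[(2R,3S,5E,8R)-3-bromo-5-chloro-2-ethyl-3,4,7,8-tetrahydro-2H-oxocin-8-yl]-2-chlorohex-3-en-5-yn-1-ol
Conditions: Bu4NF, AcOH, THF, 0 °C → rt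
Reagents that add atoms: none
Why: Fluoride cleaves the alkynyl C–Si and the O–Si bonds in one operation, and acetic acid buffering keeps the freed C6 alkoxide from closing onto the C5 chloride and the C12 bromide from eliminating.

**Compound list**

1 | propargyl alcohol | C#CCO | starting material
2 | 3-chloroprop-2-yn-1-ol | OCC#CCl | intermediate
3 | cyclic lithium alkenylalanate (Al bound to O and to the chlorine-bearing alkene carbon, cis to CH2O) | [Li+].ClC1=CCO[AlH2-]1 | intermediate
4 | (Z)-3-chloro-3-iodoprop-2-en-1-ol | OC/C=C(/Cl)I | intermediate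
5 | (Z)-1-chloro-1,3-diiodoprop-1-ene | IC/C=C(/Cl)I | intermediate
6 | (R)-2-hydroxybutanoic acid | CC[C@@H](O)C(=O)O | starting material
7 | (R)-2-hydroxy-N-methoxy-N-methylbutanamide | CC[C@@H](O)C(=O)N(C)OC | intermediate
8 | bromoacetic acid | OC(=O)CBr | starting material
9 | 2-{[(2R)-1-[methoxy(methyl)amino]-1-oxobutan-2-yl]oxy}acetic acid | CC[C@@H](OCC(=O)O)C(=O)N(C)OC | intermediate
10 | (S)-4-benzyl-2-oxazolidinone | O=C1OC[C@H](Cc2ccccc2)N1 | starting material
11 | mixed anhydride of 9 with pivalic acid | CC[C@@H](OCC(=O)OC(=O)C(C)(C)C)C(=O)N(C)OC | intermediate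
12 | (4S)-4-benzyl-3-(2-{[(2R)-1-[methoxy(methyl)amino]-1-oxobutan-2-yl]oxy}acetyl)oxazolidin-2-one | CC[C@@H](OCC(=O)N1[C@@H](Cc2ccccc2)COC1=O)C(=O)N(C)OC | intermediate
13 | sodium Z-enolate of 12 (O–Na cis to the ether oxygen) | [Na+].[O-]/C(=C\O[C@H](CC)C(=O)N(C)OC)N1[C@@H](Cc2ccccc2)COC1=O | intermediate
14 | (4S)-4-benzyl-3-[(2R,4Z)-5-chloro-5-iodo-2-{[(2R)-1-[methoxy(methyl)amino]-1-oxobutan-2-yl]oxy}pent-4-enoyl]oxazolidin-2-one | O=C1OC[C@H](Cc2ccccc2)N1C(=O)[C@@H](C/C=C(/Cl)I)O[C@H](CC)C(=O)N(C)OC | intermediate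
15 | (2R)-2-{[(2R,4Z)-5-chloro-1-hydroxy-5-iodopent-4-en-2-yl]oxy}-N-methoxy-N-methylbutanamide | OC[C@@H](C/C=C(/Cl)I)O[C@H](CC)C(=O)N(C)OC | intermediate
16 | (2R)-2-{[(2R,4Z)-5-chloro-5-iodo-1-(triisopropylsilyloxy)pent-4-en-2-yl]oxy}-N-methoxy-N-methylbutanamide | CC(C)[Si](OC[C@@H](C/C=C(/Cl)I)O[C@H](CC)C(=O)N(C)OC)(C(C)C)C(C)C | intermediate
17 | methylmagnesium bromide | C[Mg]Br | starting material
18 | (3R)-3-{[(2R,4Z)-5-chloro-5-iodo-1-(triisopropylsilyloxy)pent-4-en-2-yl]oxy}pentan-2-one | CC(C)[Si](OC[C@@H](C/C=C(/Cl)I)O[C@H](CC)C(C)=O)(C(C)C)C(C)C | intermediate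
19 | (2R,5E,8R)-5-chloro-2-ethyl-8-[(triisopropylsilyloxy)methyl]-7,8-dihydro-2H-oxocin-3(4H)-one | CC(C)[Si](OC[C@H]1C/C=C(/Cl)CC(=O)[C@@H](CC)O1)(C(C)C)C(C)C | intermediate
20 | (2R,3R,5E,8R)-5-chloro-2-ethyl-8-[(triisopropylsilyloxy)methyl]-3,4,7,8-tetrahydro-2H-oxocin-3-ol | CC(C)[Si](OC[C@H]1C/C=C(/Cl)C[C@@H](O)[C@@H](CC)O1)(C(C)C)C(C)C | intermediate
21 | (2R,3S,5E,8R)-3-bromo-5-chloro-2-ethyl-8-[(triisopropylsilyloxy)methyl]-3,4,7,8-tetrahydro-2H-oxocine | CC(C)[Si](OC[C@H]1C/C=C(/Cl)C[C@H](Br)[C@@H](CC)O1)(C(C)C)C(C)C | intermediate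
22 | [(2R,3S,5E,8R)-3-bromo-5-chloro-2-ethyl-3,4,7,8-tetrahydro-2H-oxocin-8-yl]methanol | OC[C@H]1C/C=C(/Cl)C[C@H](Br)[C@@H](CC)O1 | intermediate
23 | (2R,3S,5E,8R)-3-bromo-5-chloro-2-ethyl-3,4,7,8-tetrahydro-2H-oxocine-8-carbaldehyde | O=C[C@H]1C/C=C(/Cl)C[C@H](Br)[C@@H](CC)O1 | intermediate
24 | allyl chloride | C=CCCl | starting material
25 | (Z)-γ-chloroallyldiisopinocampheylborane, isopinocampheyl groups from (−)-α-pinene | Cl/C=C\CB([C@H]1C[C@H]2C[C@@H]([C@@H]1C)C2(C)C)[C@H]1C[C@H]2C[C@@H]([C@@H]1C)C2(C)C | intermediate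
26 | (1S,2S)-1-[(2R,3S,5E,8R)-3-bromo-5-chloro-2-ethyl-3,4,7,8-tetrahydro-2H-oxocin-8-yl]-2-chlorobut-3-en-1-ol | C=C[C@H](Cl)[C@@H](O)[C@H]1C/C=C(/Cl)C[C@H](Br)[C@@H](CC)O1 | intermediate
27 | triethylsilyl ether of 26 | C=C[C@H](Cl)[C@@H](O[Si](CC)(CC)CC)[C@H]1C/C=C(/Cl)C[C@H](Br)[C@@H](CC)O1 | intermediate
28 | ozonide (1,2,4-trioxolane) of the vinyl group of 27, epimers at the ozonide carbon | C1OC(OO1)[C@H](Cl)[C@@H](O[Si](CC)(CC)CC)[C@H]2C/C=C(/Cl)C[C@H](Br)[C@@H](CC)O2 | intermediate
29 | (2R,3S)-3-[(2R,3S,5E,8R)-3-bromo-5-chloro-2-ethyl-3,4,7,8-tetrahydro-2H-oxocin-8-yl]-2-chloro-3-(triethylsilyloxy)propanal | O=C[C@H](Cl)[C@@H](O[Si](CC)(CC)CC)[C@H]1C/C=C(/Cl)C[C@H](Br)[C@@H](CC)O1 | intermediate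
30 | 1,3-bis(triisopropylsilyl)propyne | CC(C)[Si](CC#C[Si](C(C)C)(C(C)C)C(C)C)(C(C)C)C(C)C | starting material
31 | 3-lithio-1,3-bis(triisopropylsilyl)prop-1-yne | [Li]C(C#C[Si](C(C)C)(C(C)C)C(C)C)[Si](C(C)C)(C(C)C)C(C)C | intermediate
32 | O-triethylsilyl, C1-triisopropylsilyl derivative of the target (3Z,5S,6S) | CC(C)[Si](C#C/C=C\[C@H](Cl)[C@@H](O[Si](CC)(CC)CC)[C@H]1C/C=C(/Cl)C[C@H](Br)[C@@H](CC)O1)(C(C)C)C(C)C | intermediate
33 | (1S,2S,3Z)-1-[(2R,3S,5E,8R)-3-bromo-5-chloro-2-ethyl-3,4,7,8-tetrahydro-2H-oxocin-8-yl]-2-chlorohex-3-en-5-yn-1-ol | C#C/C=C\[C@H](Cl)[C@@H](O)[C@H]1C/C=C(/Cl)C[C@H](Br)[C@@H](CC)O1 | target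

**Count and risks**

Total step count: 20. Longest linear sequence: 17 steps (steps 4–20, from 6); the three-step branch to 5 (steps 1–3) joins at step 7.

Steps most likely to fail:

1. Step 11 (ring closure). Intermolecular coupling may outrun closure of the eight-membered ring, the base may epimerise C13, or the C9=C10 alkene may drift into conjugation with the ketone. The fallback uses known ring-closing metathesis; it sets out from 12 and returns at 19. Compound 12 would be alkylated with allyl iodide under the conditions of step 7 to the (R)-allyl imide F1. Reduction with NaBH4 would give the alcohol F2, and i-Pr3SiOTf/2,6-lutidine the silyl ether F3. i-Bu2AlH at −78 °C would reduce the Weinreb amide to the α-alkoxy aldehyde F4. An indium-mediated Barbier reaction with 2,3-dichloropropene (indium metal, THF/H2O) would give the 2-chloro-homoallylic alcohol F5 as C12 epimers. Ring-closing metathesis with the second-generation Grubbs catalyst (H2IMes)(PCy3)Cl2Ru=CHPh in hot dilute toluene would form the C9=C10 chloroalkene and give the oxocenol F6. Both metathesis to cyclic alkenyl chlorides and metathesis to 2,8-cis-disubstituted oxocenes are established. Dess–Martin oxidation of F6 would converge on 19.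

2. Step 13 (bromination with inversion). The ring oxygen or the homoallylic chloroalkene may participate while the C12 alcohol is activated as its phosphonium derivative, which would erode inversion or lead to ring contraction or elimination. The fallback sets out from 20 and returns at 21. Activation is separated from displacement: ClCH2SO2Cl/2,6-lutidine would give the chloromethanesulfonate F7, which Bu4NBr in toluene at 60 °C would displace by SN2 with inversion.

3. Step 18 (ozonolysis). Ozone may also attack the ring chloroalkene, so that over-oxidation competes with cleavage of the vinyl group. The fallback sets out from 27 and returns at 29. Catalytic OsO4 with N-methylmorpholine N-oxide in acetone/H2O, which discriminates more strongly against the halogenated alkene, would give the terminal diol F8 as C4 epimers. NaIO4 in THF/H2O would then cleave the glycol to 29.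

**Further compounds**

F1 | step 11 | (4S)-4-benzyl-3-[(2R)-2-{[(2R)-1-[methoxy(methyl)amino]-1-oxobutan-2-yl]oxy}pent-4-enoyl]oxazolidin-2-one | O=C1OC[C@H](Cc2ccccc2)N1C(=O)[C@@H](CC=C)O[C@H](CC)C(=O)N(C)OC
F2 | step 11 | (2R)-2-{[(2R)-1-hydroxypent-4-en-2-yl]oxy}-N-methoxy-N-methylbutanamide | OC[C@@H](CC=C)O[C@H](CC)C(=O)N(C)OC
F3 | step 11 | (2R)-N-methoxy-N-methyl-2-{[(2R)-1-(triisopropylsilyloxy)pent-4-en-2-yl]oxy}butanamide | CC(C)[Si](OC[C@@H](CC=C)O[C@H](CC)C(=O)N(C)OC)(C(C)C)C(C)C
F4 | step 11 | (2R)-2-{[(2R)-1-(triisopropylsilyloxy)pent-4-en-2-yl]oxy}butanal | CC(C)[Si](OC[C@@H](CC=C)O[C@H](CC)C=O)(C(C)C)C(C)C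
F5 | step 11 | (5R)-2-chloro-5-{[(2R)-1-(triisopropylsilyloxy)pent-4-en-2-yl]oxy}hept-1-en-4-ol, C4 epimers | CC(C)[Si](OC[C@@H](CC=C)O[C@H](CC)C(O)CC(Cl)=C)(C(C)C)C(C)C
F6 | step 11 | (2R,5E,8R)-5-chloro-2-ethyl-8-[(triisopropylsilyloxy)methyl]-3,4,7,8-tetrahydro-2H-oxocin-3-ol, C3 epimers | CC(C)[Si](OC[C@H]1C/C=C(/Cl)CC(O)[C@@H](CC)O1)(C(C)C)C(C)C
F7 | step 13 | (2R,3R,5E,8R)-5-chloro-2-ethyl-8-[(triisopropylsilyloxy)methyl]-3,4,7,8-tetrahydro-2H-oxocin-3-yl chloromethanesulfonate | CC(C)[Si](OC[C@H]1C/C=C(/Cl)C[C@@H](OS(=O)(=O)CCl)[C@@H](CC)O1)(C(C)C)C(C)C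
F8 | step 18 | (3S,4S)-4-[(2R,3S,5E,8R)-3-bromo-5-chloro-2-ethyl-3,4,7,8-tetrahydro-2H-oxocin-8-yl]-3-chloro-4-(triethylsilyloxy)butane-1,2-diol, C2 epimers | OCC(O)[C@H](Cl)[C@@H](O[Si](CC)(CC)CC)[C@H]1C/C=C(/Cl)C[C@H](Br)[C@@H](CC)O1
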